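4 questions wait: which flask puts the most monomer in chains, and how much each flask puts there by its end.

all flasks: initiator 0.20 mM

| run | free monomer | impurity | temperature | remark | time |
|---|---|---|---|---|---|
| south-east | 0.010 M | 21 µM | 55 °C | run made earlier |  |
| east | 0.015 M | 21 µM | 66 °C | run made earlier |  |
| west | 0.020 M | 32 µM | 55 °C | run made earlier |  |
| Thursday's | 0.020 M | 21 µM | 70 °C |  | 30 h |
| Wednesday's | 0.020 M | 21 µM |  | at 50 °C until 20 h, from then on at 70 °C | 30 h |
| Saturday's | 0.020 M | 21 µM | 50 °C |  | 30 h |

| run | time / h | monomer in chains / % |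
|---|---|---|
| south-east | 10.0 | 31.7 |
| south-east | 25.0 | 65.6 |
| south-east | 48.0 | 79.9 |
| south-east | 96.0 | 84.9 |
| east | 3.00 | 19.5 |
| east | 6.00 | 39.3 |
| east | 15.0 | 63.6 |
| east | 40.0 | 74.3 |
| west | 6.00 | 23.4 |
| west | 12.0 | 45.4 |
| west | 30.0 | 72.7 |
| west | 96.0 | 85.9 |

(scatter of a reading: 0.3 percentage points)

* the best flask by amount of monomer in chains, in percent of the free monomer charged; "all alike" if 1.5 percentage points covers them all (Thursday's / Wednesday's / Saturday's / all alike)
* amount of monomer in chains at the end, in percent of the free monomer charged, Thursday's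
* amount of monomer in chains at the end, in percent of the free monomer charged, Wednesday's
* amount of monomer in chains at the end, in percent of the free monomer charged, Saturday's



Work with the fraction left, not the fraction made, and take two separate ways to each end value.

1. The clock. Suppose free monomer goes pseudo-first-order, so that ln(1/fraction left) grows in step with time. The west run's reading at 6.00 h then gives 0.0444 h⁻¹ at 55 °C, and the east run's at 6.00 h gives 0.0832 h⁻¹ at 66 °C. These two runs also differ in free monomer and impurity; I set that aside and put the whole difference on temperature. The same factor per degree then gives 0.0334 h⁻¹ at 50 °C and 0.105 h⁻¹ at 70 °C.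

2. The ceiling. Call the loss ratio the part of the charge not in chains divided by the part in chains, at a run's last reading. It reads 0.164 in the west run and 0.346 in the east run. With the same setting aside, the same factor per degree gives 0.454 at 70 °C, a reckoned ceiling of 68.8%, and 0.117 at 50 °C, a reckoned ceiling of 89.5%.

3. Which one cheats? For the east run at 40.0 h the clock says 96.4%, more than the 74.3% read. For the west run at 30.0 h it says 73.6% against 72.7% read, from a different reading. So I take the lower of the two ways for these flasks.

4. My values. Thursday's: clock 95.7%, ceiling 68.8%, so 68.8%. Saturday's: clock 63.3%, ceiling 89.5%, so 63.3%. Wednesday's: the cold clock gives 48.7% by 20 h. I then let the hot clock use up part of the rest and count 68.8% of that part as going into chains, and my estimate comes to 71.6%.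

The forecast says “It looks like dead-end polymerisation” and gives 69% (65% to 73%) for Thursday's, 75% (69% to 80%) for Wednesday's and 67% (62% to 72%) for Saturday's. Mine are lower for Wednesday's and Saturday's, but both name Wednesday's.

The flasks give 69.8% for Thursday's, 76.2% for Wednesday's and 69.9% for Saturday's, so Wednesday's is best.

    free monomer + living end → monomer in chains + living end, rate k1*[living end]*[free monomer] (k = 420 M⁻¹ h⁻¹, Ea = 40.0 kJ mol⁻¹)
    2 living end → dead end B (k = 120 M⁻¹ h⁻¹, Ea = 53.0 kJ mol⁻¹)
    free monomer → uncatalysed product (k = 0.00320 h⁻¹, Ea = 113 kJ mol⁻¹)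
    free monomer + initiator → living end + monomer in chains (k = 9.50 M⁻¹ h⁻¹, Ea = 79.0 kJ mol⁻¹)
    initiator + impurity → spent initiator A (k = 1.30 × 10⁵ M⁻¹ h⁻¹, Ea = 58.0 kJ mol⁻¹)
    (constants at 50 °C)

Thursday's result makes the loss ratio 0.433, against 0.454 reckoned. Its part outside chains at 30.0 h is 26.6% uncatalysed product and 3.67% free monomer. Now repeat Thursday's at 95 °C. From 0.346, the same factor per degree gives a loss ratio of 2.47 and a reckoned ceiling of 28.8%. That flask ends with 35.3% in chains, 64.7% uncatalysed product and 0% free monomer.

The readings stem from a simulated flask from invented constants, noise included.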